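In a closed flask the charge is conserved: free monomer, monomer in chains and whatever else forms must sum to the charge at every time. This mass balance lets me read a loss from the runs.

| setting | grey | teal | flask |
|---|---|---|---|
| free monomer | 0.39 M | 0.39 M | 0.39 M |
| initiator | 7.8 mM | 16 mM | 7.8 mM |
| remark | the very flask that is asked about, followed so far | run made earlier |  |
| time |  |  | 6.0 h |

grey run (percent of the free monomer charged)

| time / min | monomer in chains / % | crystals / % |
|---|---|---|
| 2.50 | 7.8 | 0 |
| 6.00 | 16.3 | 1.3 |
| 12.0 | 29.6 | 5.2 |
| 20.0 | 42.6 | 11.3 |
| 25.0 | 49.5 | 17.1 |
| 30.0 | 55.4 | 21.9 |
| 40.0 | 63.0 | 32.7 |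

teal run (percent of the free monomer charged)

| time / h | monomer in chains / % | crystals / % |
|---|---|---|
| 0.133 | 27.9 | 3.6 |
| 0.333 | 55.9 | 16.2 |
| 0.667 | 74.8 | 40.1 |
| 1.00 | 80.1 | 58.8 |
| 1.33 | 81.8 | 66.4 |
| 2.00 | 82.7 | 74.1 |
| 2.50 | 81.3 | 75.8 |

(standard deviation of a reading: 0.5 percentage points)

- what is said of monomer in chains includes crystals
- crystals is a solid; its amount is given per volume of the solution
- the analysis behind the earlier runs scatters by 0.5 percentage points, standard deviation

1. amount of monomer in chains and crystals together at 6.0 h, in percent of the free monomer charged
2. concentration of monomer in chains in solution at 6.0 h, in percent of saturation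

In teal the chains column falls from 82.7 % to 81.3 % between its last two readings. That column counts crystals too, and crystals rise from 74.1 % to 75.8 % over the same interval, so I suspect that dissolved chains, the column minus crystals, are leaking away. Dividing that drop by the mean dissolved share and the interval gives 0.397 /h. Grey holds less in chains than teal at 40.0 min, but I assume it reaches teal's last state by 2.50 h. Holding dissolved chains at teal's last 5.5 percentage points up to 6.0 h then gives 73.7 %.

The weak link is that drop of 1.4 points, since each reading scatters by 0.5 points. So I use teal's whole run. Counting its free monomer as zero at the last reading, 19 points are missing, against a time-summed dissolved share of 0.474 h. Their ratio is the leak, the first-order rate constant of loss from dissolved chains: 0.395 /h. For chains and crystals together in the flask at 6.0 h, I commit to 73.7 %.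

The forecast says 82 % for that total and 110 % of saturation, reading grey as a “first-order approach to a plateau”; its total differs from mine.

The flask gives 74.4 % for the total and 85.2 % of saturation.

    initiator → 2 initiating radical (k = 0.110 /h)
    free monomer + initiating radical → growing radical + monomer in chains (k = 26000 /M/s)
    free monomer + growing radical → monomer in chains + growing radical, rate k3*[growing radical]*[free monomer] (k = 2.40 × 10⁷ /M/h)
    2 growing radical → dead chain (k = 4.00 × 10⁷ /M/s)
    crystals ⇌ monomer in chains, rate k5*(cs5 - [monomer in chains]) while solid is left; crystals form when [monomer in chains] > cs5 (solubility = 22.0 mM, k = 2.30 /h)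
    monomer in chains → over-reaction product (k = 0.400 /h)

In the flask, free monomer falls from 33.4 % at 0.600 h to 0.389 % at 3.00 h, while crystals rise from 28.2 % to 74.3 %; at that later time dissolved chains stand at 101 % of saturation. By 6.0 h, over-reaction product has grown from 19.7 % to 25.6 % and crystals have shrunk to 69.6 %. Divided by the leak, that product stands for a time-summed dissolved share of 0.648 h.

Now the same flask is read at 25 h. The leak, with dissolved chains held at their level at 6.0 h, gives 38.4 % there, and the computed value is 37.9 %, with crystals at 33.1 %.

(The readings stem from a simulated flask for substances that don't exist; the scatter is artificial.)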